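**Retrosynthetic overview**

1. Lignan numbering is used: oxolane O–C7(aryl)–C8(C9H2OH)–C8'(carbinol C7')–C9'H2. The C9 hydroxymethyl and the C7' aryl carbinol sit cis on the adjacent ring carbons C8 and C8', so O–C9–C8–C8'–C7'–O is a 1,4-diol, that is, a reduced γ-lactone. The target (7S,8R,7'S,8'R) is therefore traced back (phenol unmasking, LiAlH4) to a cis-fused 4,8-diaryl-3,7-dioxabicyclo[3.3.0]octan-2-one.
2. Both rings of this bicycle are opened in one retrosynthetic operation: the lactone O–C7' bond (benzylic cation captured by the C9 acyl oxygen) and the oxolane C8–C8' bond (5-exo addition of a C8 radical to a cinnamyl ether alkene). The features that allow this are the C9 carbonyl, which stabilises the C8 radical and later traps C7', and the electron-rich 4-alkoxy-3-methoxyphenyl ring on C7', which lets the benzylic radical be oxidised to a cation.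
3. The acyclic precursor, an α-bromo-β-(cinnamyloxy) imide, comes from an Evans syn-aldol reaction of a bromoacetyl oxazolidinone with O-allylvanillin (sets C7, the only stereocentre brought in) and O-alkylation with a cinnamyl trichloroacetimidate made from the same aldehyde.
4. Ring order: oxolane (C–C), then the temporary γ-lactone (C–O) in the same flask; the lactone ring is removed again by hydride reduction, and the allyl ethers by palladium catalysis.

Key step: step 8

**Route**

Step 1
Reactants: 1 vanillin
Product: 2 4-(allyloxy)-3-methoxybenzaldehyde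
Conditions: allyl bromide, K2CO3, DMF, rt
Reagents that add atoms: allyl bromide, C=CCBr
Why: Williamson ether synthesis, in which the phenoxide of 1 displaces bromide from the allylic halide, masks the phenol as an allyl ether that should survive every later step and can be removed under neutral conditions; no stereocentre is formed.

Step 2
Reactants: 2 4-(allyloxy)-3-methoxybenzaldehyde; 3 triethyl phosphonoacetate
Product: 4 ethyl (E)-3-[4-(allyloxy)-3-methoxyphenyl]prop-2-enoate
Conditions: NaH, THF, 0 °C to rt
Reagents that add atoms: none
Why: Horner–Wadsworth–Emmons olefination of an aromatic aldehyde with a stabilised phosphonate anion should give the (E)-cinnamate, the geometry being set by the reversible addition and syn-elimination that favour the trans alkene.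

Step 3
Reactants: 4 ethyl (E)-3-[4-(allyloxy)-3-methoxyphenyl]prop-2-enoate
Product: 5 (E)-3-[4-(allyloxy)-3-methoxyphenyl]prop-2-en-1-ol
Conditions: i-Bu2AlH (2.2 equiv), CH2Cl2, −78 °C; aqueous potassium sodium tartrate
Reagents that add atoms: none
Why: 1,2-reduction of the α,β-unsaturated ester by the electrophilic aluminium hydride should give the allylic alcohol without touching the styrene or allyl ether alkenes; no stereocentre is formed.

Step 4
Reactants: 5 (E)-3-[4-(allyloxy)-3-methoxyphenyl]prop-2-en-1-ol
Product: 6 (E)-3-[4-(allyloxy)-3-methoxyphenyl]prop-2-en-1-yl 2,2,2-trichloroacetimidate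
Conditions: Cl3CCN, DBU (10 mol %), CH2Cl2, 0 °C; used without storage
Reagents that add atoms: trichloroacetonitrile, N#CC(Cl)(Cl)Cl
Why: base-catalysed addition of the alcohol to the nitrile (trichloroacetimidate formation) turns the hydroxyl into a leaving group that traces of acid can activate; no stereocentre is formed.

Step 5
Reactants: 7 (S)-4-benzyloxazolidin-2-one; 8 bromoacetyl bromide
Product: 9 (S)-4-benzyl-3-(2-bromoacetyl)oxazolidin-2-one
Conditions: n-BuLi, THF, −78 °C; then 8, −78 to 0 °C
Reagents that add atoms: none
Why: N-acylation of the lithiated oxazolidinone at the acyl bromide, which is far more electrophilic than the alkyl bromide, installs the two carbons that become C8 and C9 together with the future radical leaving group; the auxiliary stereocentre is untouched.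

Step 6
Reactants: 9 (S)-4-benzyl-3-(2-bromoacetyl)oxazolidin-2-one; 2 4-(allyloxy)-3-methoxybenzaldehyde
Product: 10 (S)-4-benzyl-3-[(2S,3R)-3-[4-(allyloxy)-3-methoxyphenyl]-2-bromo-3-hydroxypropanoyl]oxazolidin-2-one
Conditions: Bu2BOTf, Et3N, Et2O, −78 °C; then 2, −78 to 0 °C; then MeOH, pH 7 buffer, 30% H2O2, 0 °C
Reagents that add atoms: none
Why: in this Evans syn-aldol reaction the (Z)-boron enolate of 9 should add to 2 through a closed six-membered chair transition state on the enolate face opposite the auxiliary benzyl group, which sets the carbinol carbon (future C7) as drawn and the bromine-bearing carbon syn to it (the latter is erased in step 8).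

Step 7
Reactants: 10 (S)-4-benzyl-3-[(2S,3R)-3-[4-(allyloxy)-3-methoxyphenyl]-2-bromo-3-hydroxypropanoyl]oxazolidin-2-one; 6 (E)-3-[4-(allyloxy)-3-methoxyphenyl]prop-2-en-1-yl 2,2,2-trichloroacetimidate
Product: 11 (S)-4-benzyl-3-[(2S,3R)-3-[4-(allyloxy)-3-methoxyphenyl]-3-{[(E)-3-[4-(allyloxy)-3-methoxyphenyl]prop-2-en-1-yl]oxy}-2-bromopropanoyl]oxazolidin-2-one
Conditions: 6 (2 equiv), TfOH (2 mol %), 4 Å molecular sieves, Et2O, −20 to 0 °C
Reagents that add atoms: none
Why: in this acid-catalysed trichloroacetimidate O-alkylation the protonated imidate ionises to an aryl-stabilised cinnamyl cation that the secondary alcohol should capture at the unsubstituted terminus (keeping the styrene conjugated), under conditions that avoid base-induced retro-aldol cleavage or epoxide closure of the bromohydrin; the carbinol centre keeps its configuration because its C–O bond is not broken.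

Step 8
Reactants: 11 (S)-4-benzyl-3-[(2S,3R)-3-[4-(allyloxy)-3-methoxyphenyl]-3-{[(E)-3-[4-(allyloxy)-3-methoxyphenyl]prop-2-en-1-yl]oxy}-2-bromopropanoyl]oxazolidin-2-one
Product: 14 (1S,4S,5R,8S)-4,8-bis[4-(allyloxy)-3-methoxyphenyl]-3,7-dioxabicyclo[3.3.0]octan-2-one, via benzylic cation 12 (not isolated), via iminium ether 13 (not isolated)
Conditions: fac-Ir(ppy)3 (1 mol %; ppy = 2-phenylpyridinato), 2,6-lutidine (2 equiv), H2O (20 equiv), degassed MeCN (0.02 M), blue LEDs (450 nm), rt
Reagents that add atoms: water, O
Why: The photoexcited iridium complex should reduce the C–Br bond of 11 to an α-acyl radical at C8, which adds to the near alkene carbon of the cinnamyl ether and closes the oxolane through the C8–C8' bond; the resulting 4-alkoxybenzylic radical is oxidised by the tetravalent iridium complex to cation 12, the imide carbonyl oxygen captures it to give iminium ether 13, and water hydrolyses 13 to lactone 14 and the free auxiliary. The closest known reaction types are the visible-light radical–polar crossover carbolactonisation of styrenes with α-bromo carbonyl compounds and the halolactonisation of N-acyl oxazolidinones with loss of the auxiliary. The oxolane closes in the 5-exo-trig radical mode, and the γ-lactone closes by five-membered O–C bond formation onto the trigonal benzylic cation. C8 and C8' are controlled by C7: in the chair-like 5-exo transition state the C7 aryl group sits pseudo-equatorial, which places the acyl group trans to it and the new benzylic arm cis to the acyl group (7,8-trans, 8,8'-cis). C7' is set in the lactonisation, where only a cis-fused bicycle can form and the aryl group takes the convex (exo) face away from the oxolane ring. The step needs 5-exo over 6-endo closure (secured by the five-atom tether and the benzylic stabilisation of the 5-exo radical), cyclisation ahead of intermolecular addition or reduction (secured by dilution and the absence of a hydrogen-atom donor), and carbonyl capture ahead of water capture (secured by the five-membered geometry and the electron-rich aryl ring that stabilises the cation); any 8,8'-trans adduct cannot lactonise and should be separable as an open-chain by-product.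

Step 9
Reactants: 14 (1S,4S,5R,8S)-4,8-bis[4-(allyloxy)-3-methoxyphenyl]-3,7-dioxabicyclo[3.3.0]octan-2-one
Product: 15 (S)-[4-(allyloxy)-3-methoxyphenyl][(3R,4R,5S)-5-[4-(allyloxy)-3-methoxyphenyl]-4-(hydroxymethyl)oxolan-3-yl]methanol
Conditions: LiAlH4, THF, 0 °C; water work-up
Reagents that add atoms: none
Why: hydride reduction of the γ-lactone with acyl C–O cleavage should release the primary alcohol at C9 and the benzylic alcohol at C7' with retention, since no bond to a stereocentre is broken.

Step 10
Reactants: 15 (S)-[4-(allyloxy)-3-methoxyphenyl][(3R,4R,5S)-5-[4-(allyloxy)-3-methoxyphenyl]-4-(hydroxymethyl)oxolan-3-yl]methanol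
Product: 16 (S)-(4-hydroxy-3-methoxyphenyl)[(3R,4R,5S)-5-(4-hydroxy-3-methoxyphenyl)-4-(hydroxymethyl)oxolan-3-yl]methanol
Conditions: Pd(PPh3)4 (5 mol %), morpholine (10 equiv), THF, rt
Reagents that add atoms: none
Why: in this Tsuji–Trost-type deallylation zerovalent palladium ionises the two aryl allyl ethers to π-allyl complexes and phenoxides and morpholine traps the allyl groups, under neutral conditions that should leave the benzylic alcohol, the benzylic ether and all four stereocentres untouched.

**Compound list**

1 | vanillin (4-hydroxy-3-methoxybenzaldehyde) | O=Cc1ccc(O)c(OC)c1 | starting material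
2 | 4-(allyloxy)-3-methoxybenzaldehyde | O=Cc1ccc(OCC=C)c(OC)c1 | intermediate
3 | triethyl phosphonoacetate | CCOC(=O)CP(=O)(OCC)OCC | starting material
4 | ethyl (E)-3-[4-(allyloxy)-3-methoxyphenyl]prop-2-enoate | CCOC(=O)/C=C/c1ccc(OCC=C)c(OC)c1 | intermediate
5 | (E)-3-[4-(allyloxy)-3-methoxyphenyl]prop-2-en-1-ol | OC/C=C/c1ccc(OCC=C)c(OC)c1 | intermediate
6 | (E)-3-[4-(allyloxy)-3-methoxyphenyl]prop-2-en-1-yl 2,2,2-trichloroacetimidate | N=C(OC/C=C/c1ccc(OCC=C)c(OC)c1)C(Cl)(Cl)Cl | intermediate
7 | (S)-4-benzyloxazolidin-2-one | O=C1N[C@@H](Cc2ccccc2)CO1 | starting material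
8 | bromoacetyl bromide | O=C(Br)CBr | starting material
9 | (S)-4-benzyl-3-(2-bromoacetyl)oxazolidin-2-one | O=C(CBr)N1C(=O)OC[C@@H]1Cc1ccccc1 | intermediate
10 | (S)-4-benzyl-3-[(2S,3R)-3-[4-(allyloxy)-3-methoxyphenyl]-2-bromo-3-hydroxypropanoyl]oxazolidin-2-one | O=C([C@@H](Br)[C@H](O)c1ccc(OCC=C)c(OC)c1)N1C(=O)OC[C@@H]1Cc1ccccc1 | intermediate
11 | (S)-4-benzyl-3-[(2S,3R)-3-[4-(allyloxy)-3-methoxyphenyl]-3-{[(E)-3-[4-(allyloxy)-3-methoxyphenyl]prop-2-en-1-yl]oxy}-2-bromopropanoyl]oxazolidin-2-one | O=C([C@@H](Br)[C@H](OC/C=C/c1ccc(OCC=C)c(OC)c1)c1ccc(OCC=C)c(OC)c1)N1C(=O)OC[C@@H]1Cc1ccccc1 | intermediate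
12 | benzylic cation (oxolane closed; imide still attached; cation at C7') | O=C(N1C(=O)OC[C@@H]1Cc1ccccc1)[C@@H]1[C@@H](c2ccc(OCC=C)c(OC)c2)OC[C@@H]1[CH+]c1ccc(OCC=C)c(OC)c1 | intermediate
13 | iminium ether (bicyclic O-alkylated imide cation) | C1(=[N+]2C(=O)OC[C@@H]2Cc2ccccc2)O[C@H](c2ccc(OCC=C)c(OC)c2)[C@H]2CO[C@H](c3ccc(OCC=C)c(OC)c3)[C@@H]12 | intermediate
14 | (1S,4S,5R,8S)-4,8-bis[4-(allyloxy)-3-methoxyphenyl]-3,7-dioxabicyclo[3.3.0]octan-2-one (cis-fused; both aryl groups exo) | O=C1O[C@H](c2ccc(OCC=C)c(OC)c2)[C@H]2CO[C@H](c3ccc(OCC=C)c(OC)c3)[C@@H]12 | intermediate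
15 | (S)-[4-(allyloxy)-3-methoxyphenyl][(3R,4R,5S)-5-[4-(allyloxy)-3-methoxyphenyl]-4-(hydroxymethyl)oxolan-3-yl]methanol | COc1cc([C@@H](O)[C@H]2CO[C@H](c3ccc(OCC=C)c(OC)c3)[C@H]2CO)ccc1OCC=C | intermediate
16 | (S)-(4-hydroxy-3-methoxyphenyl)[(3R,4R,5S)-5-(4-hydroxy-3-methoxyphenyl)-4-(hydroxymethyl)oxolan-3-yl]methanol, (7S,8R,7'S,8'R) | COc1cc([C@@H](O)[C@H]2CO[C@H](c3ccc(O)c(OC)c3)[C@H]2CO)ccc1O | target

**Step count**

Total: 10 steps. Longest linear sequence: 8 steps (steps 1, 2, 3, 4, 7, 8, 9, 10).

**Steps most likely to fail**

Step 8 (key step). The benzylic radical may not be oxidised cleanly (hydrogen abstraction or dimerisation instead of cation formation), the cation may be captured by water instead of the acyl oxygen, or the 5-exo closure may show too little cis selectivity. The fallback sets out from 11 and separates the radical event from the polar one. A copper-catalysed bromine atom-transfer radical cyclisation (CuBr, monovalent copper, with tris(2-pyridylmethyl)amine in 1,2-dichloroethane at 60 °C) should give the oxolane benzylic bromide F1 as a mixture at the bromine-bearing carbon. A separate silver-assisted ionisation (AgOTf, 2,6-lutidine, MeCN–H2O, 0 °C) should then funnel both epimers through the same cation into lactonisation, and the route is rejoined at 14.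

Step 7. The imidate may rearrange to the N-allylic trichloroacetamide, or the cinnamyl cation may alkylate an arene faster than the hindered, electron-poor alcohol reacts; acid may also ionise the benzylic carbinol and erode its configuration. The fallback sets out from 5 and 10 and replaces acid-catalysed cation transfer by a silver-assisted halide displacement under buffered, non-acidic conditions. Alcohol 5 is converted with PBr3 (Et2O, 0 °C) into the cinnamyl bromide F2, which should alkylate 10 in the presence of AgOTf and 2,6-di-tert-butyl-4-methylpyridine (CH2Cl2, −40 °C); the route is rejoined at 11.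

Step 10. Once the phenols are free, the amine may promote ionisation of the 4-hydroxybenzylic alcohol through a quinone methide (epimerisation at C7' or closure onto the C9 hydroxyl to the furofuran), and allyl groups may be transferred to the free alcohols. The fallback sets out from 15 and avoids π-allyl chemistry. Isomerisation of both allyl ethers with [Ir(cod)(PMePh2)2]PF6 (activated with H2, THF, rt) should give the bis(prop-1-enyl) ether F3, and neutral hydrolysis of the enol ethers (HgCl2, HgO, acetone–water, rt) should release the phenols; the route is rejoined at 16.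

**Further compounds**

F1 | step 8 | (4S)-3-{[(2S,3S,4R)-2-[4-(allyloxy)-3-methoxyphenyl]-4-{[4-(allyloxy)-3-methoxyphenyl](bromo)methyl}oxolan-3-yl]carbonyl}-4-benzyloxazolidin-2-one (mixture at the bromine-bearing carbon) | O=C(N1C(=O)OC[C@@H]1Cc1ccccc1)[C@@H]1[C@@H](c2ccc(OCC=C)c(OC)c2)OC[C@@H]1C(Br)c1ccc(OCC=C)c(OC)c1
F2 | step 7 | (E)-1-(allyloxy)-4-(3-bromoprop-1-en-1-yl)-2-methoxybenzene | BrC/C=C/c1ccc(OCC=C)c(OC)c1
F3 | step 10 | (S)-{3-methoxy-4-[(E)-prop-1-en-1-yloxy]phenyl}[(3R,4R,5S)-4-(hydroxymethyl)-5-{3-methoxy-4-[(E)-prop-1-en-1-yloxy]phenyl}oxolan-3-yl]methanol | COc1cc([C@@H](O)[C@H]2CO[C@H](c3ccc(O/C=C/C)c(OC)c3)[C@H]2CO)ccc1O/C=C/C
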